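The earlier runs and the new flask come from a simulation with constants of no real substance, noise included.

Percent of the J charged is the unit you need, for L and for J alike.

| flask | J | E | remark | time |
|---|---|---|---|---|
| amber | 0.022 M | 3 equiv (fed, over 8.0 min) | run made earlier; the fed solution adds 0.20 times the starting volume |  |
| flask | 0.022 M | 2.00 equiv (fed, over 8.0 min) | the fed solution adds 0.20 times the starting volume | 2.5 h |

- amber (time / min: L / %, J / %): 2.50: 19, 75; 6.00: 37, 47; 12.0: 54, 24; 20.0: 65, 9; 25.0: 71, 5; 40.0: 73, 3; 50.0: 73, 0

(each reading ± 2 percentage points)

* amount of L in percent of the J charged, at 30 min, 80 min and 2.5 h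

- amounts are per litre of the starting volume; all of the dose is in the solution fed
- what may be going on: J -> G; J -> L; G -> Q; E + G <-> Z; Q -> L

Divide the L gained in the amber run by the J lost, and time drops out. At 20.0 min that ratio reads 71.4%: I take this reading as the direct share, the L formed per J lost, a selectivity. At 12.0 min it reads 71.1%. I take the remainder, 28.6%, to leave by the route through G.

The same reading of J at 20.0 min gives a first-order constant of 0.120 min⁻¹. E stands in neither offered step that uses J, so I draw the same J curve for the new flask.

Now draw L for the new flask. It starts steep, and its starting tangent reaches the direct share at 8.33 min. At the half-life of J on my curve, 5.76 min, I put L at 35.7%. The knee comes next. At 30 min, my curve has J at 2.70%, so I commit to 69.5% of L. My curve then runs into a shelf at 71.4%.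

After the shelf I expect a creep. The amber run ends 1.6 percentage points above the shelf, and a reading scatters by 2 points, so I can read no slope from it.

The forecast gives 72%, 75% and 78%, and it calls the leakage “poorly bounded”. Its first point lies above my 69.5%.

    J → G (k = 0.0310 min⁻¹)
    J → L (k = 0.0790 min⁻¹)
    G → Q (k = 0.0220 min⁻¹)
    E + G ⇌ Z (K = 15.0 M⁻¹, k = 1.80 M⁻¹ min⁻¹)
    Q → L (k = 0.0110 min⁻¹)

The new flask gives 70.3%, 78.4% and 86.7%. At 2.50 h it still holds 9.41% of Q. Now subtract the direct share 71.4%, a reading from the amber run, from its L. At 80 min that leaves 7 points of L, a quarter of the 28.6% I gave to the route through G. At 2.5 h it leaves 15 points, about half of that 28.6%.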